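**Retrosynthetic overview**
1. Target ⇐ Luche reduction of a C7 formyl group ⇐ Shi epoxidation of C10=C11 (oxirane formed last) ⇐ senecioylation of the C1 alcohol.
2. The 11-membered carbocycle (formed first) ⇐ intramolecular Nozaki–Hiyama–Kishi closure of the C1–C11 bond (alkenyl iodide onto enal).
3. Open-chain iodo dialdehyde ⇐ Wittig construction of C6=C7 with a formyl-stabilised ylide, allylic oxidation at C1, and oxyselenation of the prenyl terminus to the side-chain tertiary allylic alcohol.
4. C4 quaternary stereocentre together with the C2=C3 alkene ⇐ organocatalytic enantioselective conjugate alkenylation of citral with a hydroxypropenyl trifluoroborate (first stereocentre).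
5. Building blocks: citral, a propenol pinacol boronate, 6-chlorohex-2-yne, ethyl formate, senecioic acid.

Locants C1–C11 are the ring positions of the target: C1 carries the ester oxygen, C2=C3 is the trans alkene, C4 is the quaternary carbon, C6=C7 is the alkene whose C7 carries the hydroxymethyl group, and C10/C11 are the oxirane carbons (C11 carries the methyl).

Assumption: boronate 1 and 6-chlorohex-2-yne 5 are taken as catalogue compounds, and commercial citral is used as its E/Z mixture.

**Step 1**
Reactants: 1 (E)-3-(4,4,5,5-tetramethyl-1,3,2-dioxaborolan-2-yl)prop-2-en-1-ol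
Product: 2 potassium (E)-trifluoro(3-hydroxyprop-1-en-1-yl)borate
Conditions: KHF2 (4 equiv), MeOH–H2O, rt
Reagents that add atoms: potassium hydrogen difluoride, [K+].[F-].F
Why: Boronate-to-trifluoroborate exchange with KHF2; the E alkene is untouched.

**Step 2**
Reactants: 3 citral (3,7-dimethylocta-2,6-dienal, E/Z mixture); 2 potassium (E)-trifluoro(3-hydroxyprop-1-en-1-yl)borate
Product: 4 (3R,4E)-6-hydroxy-3-methyl-3-(4-methylpent-3-en-1-yl)hex-4-enal
Conditions: (S)-2-tert-butyl-3-methylimidazolidin-4-one trifluoroacetate (20 mol %), HF (48% aq., 1.0 equiv), DME, −20 °C, 72 h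
Reagents that add atoms: none
Why: Proposed new method: iminium-catalysed enantioselective conjugate alkenylation of a β,β-disubstituted enal, in which citral forms an iminium ion whose E and Z isomers interconvert through the dienamine, the alkenyltrifluoroborate attacks the β-carbon through its boron-bearing carbon on the face left open by the tert-butyl group (Friedel–Crafts-type ipso attack, loss of BF3 trapped as KBF4, E geometry retained), and hydrolysis releases 4 with the C4 quaternary centre set by the catalyst (the S catalyst is chosen by analogy with the facial sense of hydride transfer to β,β-disubstituted enals under this imidazolidinone; the R catalyst would give ent-4); the closest known reactions are the imidazolidinone-catalysed addition of alkenyl- and heteroaryl-trifluoroborates to β-monosubstituted enals and the organocatalytic hydride and nitroalkane additions to β,β-disubstituted enals.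

**Step 3**
Reactants: 5 6-chlorohex-2-yne
Product: 7 (E)-6-chloro-2-iodohex-2-ene, via alkenylzirconocene chloride 6 (not isolated)
Conditions: Cp2Zr(H)Cl (2.2 equiv), THF, 40 °C; then I2, 0 °C
Reagents that add atoms: iodine, II
Why: Hydrozirconation–iodination: syn Zr–H addition, equilibration with excess Cp2Zr(H)Cl to put zirconium on the methyl-bearing carbon, and iododezirconation with retention give the (E)-2-iodo-2-alkene.

**Step 4**
Reactants: 7 (E)-6-chloro-2-iodohex-2-ene
Product: 9 [(E)-5-iodohex-4-en-1-yl]triphenylphosphonium iodide, via (E)-2,6-diiodohex-2-ene 8 (not isolated)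
Conditions: NaI (1.5 equiv), PPh3 (1.2 equiv), MeCN, reflux
Reagents that add atoms: sodium iodide, [Na+].[I-]; triphenylphosphine, c1ccc(cc1)P(c1ccccc1)c1ccccc1
Why: Finkelstein exchange followed by SN2 quaternisation of PPh3 at the primary carbon; the alkenyl iodide is inert.

**Step 5**
Reactants: 9 [(E)-5-iodohex-4-en-1-yl]triphenylphosphonium iodide
Product: 11 (E)-6-iodo-2-(triphenylphosphoranylidene)hept-5-enal, via non-stabilised ylide 10 (not isolated)
Conditions: KOtBu (2.1 equiv), THF, 0 °C; then HCO2Et, 0 °C to rt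
Reagents that add atoms: ethyl formate, CCOC=O
Why: C-Formylation of a phosphorus ylide with ethyl formate, followed by deprotonation to the formyl-stabilised ylide.

**Step 6**
Reactants: 4 (3R,4E)-6-hydroxy-3-methyl-3-(4-methylpent-3-en-1-yl)hex-4-enal; 11 (E)-6-iodo-2-(triphenylphosphoranylidene)hept-5-enal
Product: 12 (2E,5R,6E)-8-hydroxy-2-[(3E)-4-iodopent-3-en-1-yl]-5-methyl-5-(4-methylpent-3-en-1-yl)octa-2,6-dienal
Conditions: toluene, 90 °C
Reagents that add atoms: none
Why: Wittig reaction of a formyl-stabilised α-alkyl ylide gives the (E)-2-alkyl enal (formyl trans to C5, C8 cis to C5), which is the ring-cis geometry needed at C6=C7; the product enal is less electrophilic than 4, which limits over-olefination.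

**Step 7**
Reactants: 12 (2E,5R,6E)-8-hydroxy-2-[(3E)-4-iodopent-3-en-1-yl]-5-methyl-5-(4-methylpent-3-en-1-yl)octa-2,6-dienal
Product: 13 (2E,5R,6E)-2-[(3E)-4-iodopent-3-en-1-yl]-5-methyl-5-(4-methylpent-3-en-1-yl)octa-2,6-dienedial
Conditions: MnO2 (20 equiv), CH2Cl2, rt
Reagents that add atoms: none
Why: Allylic alcohol oxidation with MnO2 converts the only allylic alcohol into the C1 enal.

**Step 8**
Reactants: 13 (2E,5R,6E)-2-[(3E)-4-iodopent-3-en-1-yl]-5-methyl-5-(4-methylpent-3-en-1-yl)octa-2,6-dienedial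
Product: 16 (2E,5R,6E)-5-[(2E)-4-hydroxy-4-methylpent-2-en-1-yl]-2-[(3E)-4-iodopent-3-en-1-yl]-5-methylocta-2,6-dienedial, via β-hydroxy selenide 14 (not isolated), via selenoxide 15 (not isolated)
Conditions: N-(phenylselanyl)phthalimide (1.2 equiv), H2O (5 equiv), camphorsulfonic acid (10 mol %), CH2Cl2, rt; then NaIO4 (3 equiv), THF–MeOH–H2O, rt
Reagents that add atoms: water, O
Why: Hydroxyselenation then selenoxide syn-elimination: PhSe+ adds to the only electron-rich alkene (both enals and the iodoalkene are deactivated), water opens the seleniranium ion at the tertiary carbon, and the selenoxide can only eliminate away from the carbinol to give the (E)-allylic tertiary alcohol.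

**Step 9**
Reactants: 16 (2E,5R,6E)-5-[(2E)-4-hydroxy-4-methylpent-2-en-1-yl]-2-[(3E)-4-iodopent-3-en-1-yl]-5-methylocta-2,6-dienedial
Product: 17 (1S,2E,4R,6E,10E)-1-hydroxy-4-[(2E)-4-hydroxy-4-methylpent-2-en-1-yl]-4,11-dimethylcycloundeca-2,6,10-triene-7-carbaldehyde (target ring locants)
Conditions: CrCl2 (8 equiv), N-[2-(4-isopropyl-4,5-dihydrooxazol-2-yl)-6-methylphenyl]methanesulfonamide (8.8 equiv, as the single enantiomer that gives the 1S alcohol), Et3N (8.8 equiv), NiCl2 (0.5 equiv), THF–MeCN, rt, slow addition of 16 to 2 mM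
Reagents that add atoms: none
Why: Intramolecular Nozaki–Hiyama–Kishi reaction: nickel-mediated activation of the C11–I bond and transfer to chromium give a configurationally stable alkenylchromium species that adds 1,2 to the C1 enal (closure onto the C7 formyl group would need an E-cyclohexene), and the chiral trivalent chromium–sulfonamide complex, not the remote C4 centre, sets C1 as S.

**Step 10**
Reactants: 17 (1S,2E,4R,6E,10E)-1-hydroxy-4-[(2E)-4-hydroxy-4-methylpent-2-en-1-yl]-4,11-dimethylcycloundeca-2,6,10-triene-7-carbaldehyde; 18 3-methylbut-2-enoic acid (senecioic acid)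
Product: 19 (1S,2E,4R,6E,10E)-7-formyl-4-[(2E)-4-hydroxy-4-methylpent-2-en-1-yl]-4,11-dimethylcycloundeca-2,6,10-trien-1-yl 3-methylbut-2-enoate
Conditions: DCC (1.5 equiv), DMAP (0.2 equiv), CH2Cl2, 0 °C to rt
Reagents that add atoms: none
Why: Steglich esterification acylates the secondary C1 alcohol and leaves the tertiary allylic alcohol alone; carbodiimide activation avoids the ketene pathway that deconjugates senecioyl chloride, and C1 is not touched (O-acylation).

**Step 11**
Reactants: 19 (1S,2E,4R,6E,10E)-7-formyl-4-[(2E)-4-hydroxy-4-methylpent-2-en-1-yl]-4,11-dimethylcycloundeca-2,6,10-trien-1-yl 3-methylbut-2-enoate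
Product: 20 (1S,2E,4R,6E,10R,11S)-10,11-epoxy-7-formyl-4-[(2E)-4-hydroxy-4-methylpent-2-en-1-yl]-4,11-dimethylcycloundeca-2,6-dien-1-yl 3-methylbut-2-enoate
Conditions: 1,2:4,5-di-O-isopropylidene-β-D-erythro-2,3-hexodiulo-2,6-pyranose (D-fructose-derived Shi ketone, 30 mol %), KHSO5 (as Oxone, 2KHSO5·KHSO4·K2SO4, 1.4 equiv), K2CO3, Bu4NHSO4 (cat.), MeCN–dimethoxymethane / aq. Na2B4O7 buffer (pH 10.5), 0 °C
Reagents that add atoms: potassium peroxymonosulfate, [K+].[O-]S(=O)(=O)OO
Why: Shi epoxidation (chiral dioxirane, spiro transition state): the D-fructose-derived ketone delivers oxygen to the face of the E-trisubstituted C10=C11 bond that gives 10R,11S (threo to the C1 ester); the enal, the enoate and the two hindered 1,2-disubstituted alkenes are less nucleophilic.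

**Step 12**
Reactants: 20 (1S,2E,4R,6E,10R,11S)-10,11-epoxy-7-formyl-4-[(2E)-4-hydroxy-4-methylpent-2-en-1-yl]-4,11-dimethylcycloundeca-2,6-dien-1-yl 3-methylbut-2-enoate
Product: 21 CNP0248133.1 (target)
Conditions: NaBH4, CeCl3·7H2O, MeOH, −40 °C
Reagents that add atoms: none
Why: Luche reduction converts the enal 1,2 into the primary allylic alcohol and leaves the senecioate and the oxirane intact; the formyl group has acted as a latent hydroxymethyl group that kept C6=C7 inert to the dioxirane.

**Compound list**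
1 | (E)-3-(4,4,5,5-tetramethyl-1,3,2-dioxaborolan-2-yl)prop-2-en-1-ol | OC/C=C/B1OC(C)(C)C(C)(C)O1 | starting material
2 | potassium (E)-trifluoro(3-hydroxyprop-1-en-1-yl)borate | OC/C=C/[B-](F)(F)F.[K+] | intermediate
3 | citral (E/Z mixture) | CC(C)=CCCC(C)=CC=O | starting material
4 | (3R,4E)-6-hydroxy-3-methyl-3-(4-methylpent-3-en-1-yl)hex-4-enal | OC/C=C/[C@](C)(CCC=C(C)C)CC=O | intermediate
5 | 6-chlorohex-2-yne | CC#CCCCCl | starting material
6 | chlorobis(cyclopentadienyl)[(E)-6-chlorohex-2-en-2-yl]zirconium | C/C(=C\CCCCl)[Zr](Cl)(C1C=CC=C1)C1C=CC=C1 | intermediate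
7 | (E)-6-chloro-2-iodohex-2-ene | C/C(I)=C\CCCCl | intermediate
8 | (E)-2,6-diiodohex-2-ene | C/C(I)=C\CCCI | intermediate
9 | [(E)-5-iodohex-4-en-1-yl]triphenylphosphonium iodide | C/C(I)=C\CCC[P+](c1ccccc1)(c1ccccc1)c1ccccc1.[I-] | intermediate
10 | [(E)-5-iodohex-4-en-1-ylidene]triphenylphosphorane | C/C(I)=C\CCC=P(c1ccccc1)(c1ccccc1)c1ccccc1 | intermediate
11 | (E)-6-iodo-2-(triphenylphosphoranylidene)hept-5-enal | C/C(I)=C\CCC(C=O)=P(c1ccccc1)(c1ccccc1)c1ccccc1 | intermediate
12 | (2E,5R,6E)-8-hydroxy-2-[(3E)-4-iodopent-3-en-1-yl]-5-methyl-5-(4-methylpent-3-en-1-yl)octa-2,6-dienal | OC/C=C/[C@](C)(CCC=C(C)C)C/C=C(/C=O)CC/C=C(\C)I | intermediate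
13 | (2E,5R,6E)-2-[(3E)-4-iodopent-3-en-1-yl]-5-methyl-5-(4-methylpent-3-en-1-yl)octa-2,6-dienedial | O=C/C=C/[C@](C)(CCC=C(C)C)C/C=C(/C=O)CC/C=C(\C)I | intermediate
14 | (2E,5R,6E)-5-[4-hydroxy-4-methyl-3-(phenylselanyl)pentyl]-2-[(3E)-4-iodopent-3-en-1-yl]-5-methylocta-2,6-dienedial (epimers at the selenium-bearing carbon) | O=C/C=C/[C@](C)(CCC([Se]c1ccccc1)C(C)(C)O)C/C=C(/C=O)CC/C=C(\C)I | intermediate
15 | selenoxide of 14 | O=C/C=C/[C@](C)(CCC([Se](=O)c1ccccc1)C(C)(C)O)C/C=C(/C=O)CC/C=C(\C)I | intermediate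
16 | (2E,5R,6E)-5-[(2E)-4-hydroxy-4-methylpent-2-en-1-yl]-2-[(3E)-4-iodopent-3-en-1-yl]-5-methylocta-2,6-dienedial | O=C/C=C/[C@](C)(C/C=C/C(C)(C)O)C/C=C(/C=O)CC/C=C(\C)I | intermediate
17 | (1S,2E,4R,6E,10E)-1-hydroxy-4-[(2E)-4-hydroxy-4-methylpent-2-en-1-yl]-4,11-dimethylcycloundeca-2,6,10-triene-7-carbaldehyde | O[C@H]1/C=C/[C@](C)(C/C=C/C(C)(C)O)C/C=C(/C=O)CC/C=C1\C | intermediate
18 | 3-methylbut-2-enoic acid (senecioic acid) | CC(C)=CC(=O)O | starting material
19 | (1S,2E,4R,6E,10E)-7-formyl-4-[(2E)-4-hydroxy-4-methylpent-2-en-1-yl]-4,11-dimethylcycloundeca-2,6,10-trien-1-yl 3-methylbut-2-enoate | CC(C)=CC(=O)O[C@H]1/C=C/[C@](C)(C/C=C/C(C)(C)O)C/C=C(/C=O)CC/C=C1\C | intermediate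
20 | (1S,2E,4R,6E,10R,11S)-10,11-epoxy-7-formyl-4-[(2E)-4-hydroxy-4-methylpent-2-en-1-yl]-4,11-dimethylcycloundeca-2,6-dien-1-yl 3-methylbut-2-enoate | CC(C)=CC(=O)O[C@H]1/C=C/[C@](C)(C/C=C/C(C)(C)O)C/C=C(/C=O)CC[C@H]2O[C@]12C | intermediate
21 | CNP0248133.1 | CC(C)=CC(=O)O[C@H]1/C=C/[C@](C)(C/C=C/C(C)(C)O)C/C=C(/CO)CC[C@H]2O[C@]12C | target

**Totals**
Total step count: 12. Longest linear sequence: 10 steps (5 → 7 → 9 → 11 → 12 → 13 → 16 → 17 → 19 → 20 → 21).

**Three steps most likely to fail**

Step 2 (the proposed new method). The iminium ion of a β,β-disubstituted enal is hindered and weakly electrophilic, so the trifluoroborate may protodeboronate or add too slowly, and the facial sense is assigned only by analogy. The fallback uses known chemistry, sets out from citral 3 and returns at dialdehyde 13. Citral 3 and commercial 2-(2-nitroethyl)-1,3-dioxolane undergo the known (S)-diphenylprolinol trimethylsilyl ether-catalysed Michael addition of a nitroalkane to a β,β-disubstituted enal, giving nitro aldehyde F1 (C4 set as R, nitro-bearing carbon as an epimer mixture). Wittig reaction of nitro aldehyde F1 with ylide 11 (toluene, 90 °C) gives enal F2. Dilute aqueous HCl in THF cleaves the dioxolane to β-nitro aldehyde F3, which loses nitrous acid on treatment with Et3N to give the E enal, that is 13.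

Step 9. The 11-membered closure competes with oligomerisation (two aldehydes are present), and the level of induction of the sulfonamide ligand on this enal is not secured. The fallback sets C1 by ketone reduction instead of by C–C bond formation; it sets out from 16 and returns at 17. Closing 16 without chiral ligand (CrCl2, NiCl2 cat., DMSO, 2 mM) gives 17 mixed with its C1 epimer F4. MnO2 oxidises the mixture to the cross-conjugated ketone F5. (R)-Me-CBS oxazaborolidine with catecholborane (−78 °C) reduces the ketone to the 1S alcohol (the α-methylalkenyl side acting as the large group) and also the formyl group, giving diol F6. TEMPO with PhI(OAc)2 then reoxidises only the primary allylic alcohol and returns 17.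

Step 11. The ring may expose the other face of C10=C11 and override the catalyst (giving the erythro epoxide), and the side-chain alkene or the formyl group may be oxidised competitively. The fallback builds the oxirane by displacement instead of direct oxygen transfer; it sets out from 19 and returns at 20. NBS in aqueous DME at 0 °C gives bromohydrin F7 (water opens the bromonium ion anti at the tertiary C11). K2CO3 in MeOH at 0 °C closes it to 20 with inversion at C10. Because the oxirane oxygen ends up on the face opposite to the one attacked by the electrophile, this route is complementary to direct epoxidation if external reagents prefer the wrong face.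

Further compounds
F1 | step 2 | (3R)-5-(1,3-dioxolan-2-yl)-3-methyl-3-(4-methylpent-3-en-1-yl)-4-nitropentanal (epimers at C4) | [O-][N+](=O)C(CC1OCCO1)[C@](C)(CCC=C(C)C)CC=O
F2 | step 2 | (2E,5R)-5-[2-(1,3-dioxolan-2-yl)-1-nitroethyl]-2-[(3E)-4-iodopent-3-en-1-yl]-5,9-dimethyldeca-2,8-dienal | [O-][N+](=O)C(CC1OCCO1)[C@](C)(CCC=C(C)C)C/C=C(/C=O)CC/C=C(\C)I
F3 | step 2 | (2E,5R)-2-[(3E)-4-iodopent-3-en-1-yl]-5,9-dimethyl-5-(1-nitro-3-oxopropyl)deca-2,8-dienal | [O-][N+](=O)C(CC=O)[C@](C)(CCC=C(C)C)C/C=C(/C=O)CC/C=C(\C)I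
F4 | step 9 | (1R,2E,4R,6E,10E)-1-hydroxy-4-[(2E)-4-hydroxy-4-methylpent-2-en-1-yl]-4,11-dimethylcycloundeca-2,6,10-triene-7-carbaldehyde | O[C@@H]1/C=C/[C@](C)(C/C=C/C(C)(C)O)C/C=C(/C=O)CC/C=C1\C
F5 | step 9 | (2E,4R,6E,10E)-4-[(2E)-4-hydroxy-4-methylpent-2-en-1-yl]-4,11-dimethyl-1-oxocycloundeca-2,6,10-triene-7-carbaldehyde | O=C1/C=C/[C@](C)(C/C=C/C(C)(C)O)C/C=C(/C=O)CC/C=C1\C
F6 | step 9 | (1S,2E,4R,6E,10E)-7-(hydroxymethyl)-4-[(2E)-4-hydroxy-4-methylpent-2-en-1-yl]-4,11-dimethylcycloundeca-2,6,10-trien-1-ol | O[C@H]1/C=C/[C@](C)(C/C=C/C(C)(C)O)C/C=C(/CO)CC/C=C1\C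
F7 | step 11 | (1S,2E,4R,6E,10S,11R)-10-bromo-7-formyl-11-hydroxy-4-[(2E)-4-hydroxy-4-methylpent-2-en-1-yl]-4,11-dimethylcycloundeca-2,6-dien-1-yl 3-methylbut-2-enoate | CC(C)=CC(=O)O[C@H]1/C=C/[C@](C)(C/C=C/C(C)(C)O)C/C=C(/C=O)CC[C@H](Br)[C@]1(C)O
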